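Z, the limiting reagent at 1.20 equiv of X, is asked for at 30 h, together with E and D.

| flask | Z | X | remark | time |
|---|---|---|---|---|
| Monday's | 0.80 M | 1.2 equiv | run made earlier |  |
| Tuesday's | 1.8 M | 1.2 equiv | run made earlier |  |
| Saturday's | 1.2 M | 1.8 equiv | run made earlier |  |
| flask | 1.2 M | 1.20 equiv |  | 30 h |

| run | time / h | Z / % | E / % | D / % |
|---|---|---|---|---|
| Monday's | 2.50 | 93.3 | 6.8 | 0.4 |
| Monday's | 5.00 | 87.5 | 10.2 | 0.7 |
| Monday's | 8.00 | 81.5 | 14.3 | 1.5 |
| Monday's | 10.0 | 77.8 | 16.6 | 2.1 |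
| Monday's | 12.0 | 74.6 | 18.0 | 3.0 |
| Monday's | 15.0 | 69.4 | 21.6 | 4.0 |
| Monday's | 20.0 | 63.5 | 24.4 | 4.8 |
| Tuesday's | 1.33 | 92.0 | 6.9 | 0.6 |
| Tuesday's | 2.00 | 89.3 | 10.1 | 0.7 |
| Tuesday's | 3.00 | 83.9 | 13.5 | 1.6 |
| Tuesday's | 5.00 | 76.0 | 19.2 | 2.3 |
| Tuesday's | 8.00 | 65.6 | 26.0 | 4.0 |
| Tuesday's | 12.0 | 56.0 | 32.8 | 5.2 |
| Tuesday's | 20.0 | 42.0 | 41.0 | 8.1 |
| Saturday's | 1.50 | 91.4 | 7.5 | 0.5 |
| Saturday's | 5.00 | 75.3 | 20.3 | 2.3 |
| Saturday's | 8.00 | 64.5 | 27.5 | 4.9 |
| Saturday's | 12.0 | 53.8 | 33.9 | 7.5 |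
| Saturday's | 20.0 | 38.4 | 42.3 | 10.6 |

(readings scatter by 0.3 percentage points)

1. Z at 30 h, in percent of the Z charged
2. E at 30 h, in percent of the Z charged
3. D at 30 h, in percent of the Z charged

- a reading or a percentage of E counts all its forms, free or not

Take the main step first, Z + X → E. The early loss of Z, as a fraction per hour, reads 0.0268 /h on Monday, 0.0602 /h on Tuesday and 0.0573 /h on Saturday. At equal equivalents, Tuesday over Monday is 2.25, and the charges of Z stand at 2.25. Saturday's flask holds as much X as Tuesday's but less Z, and its figure sits nearer Tuesday's than Monday's. So the rate reads as a product of two concentrations. With z the fraction of Z left, c°Z its charge and r the equivalents of X: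

−dc_Z/dt = k·c_Z·c_X

ln[(r − 1 + z)/(r·z)] = (r − 1)·k·c°Z·t

At fixed r, z therefore follows the charge-time, the charge of Z multiplied by the hours: 36.0 M·h for this flask. Tuesday's last reading has 36.0 M·h, so my own reckoning puts Z near 42.0%.

Next comes X + E → D, which the rising D suggests. Its rate holds c_E as well, and this step does not show that the charge-time serves as the clock for D, so Tuesday's 8.1%, read at the same charge-time, is a rough figure for D in my own reckoning and no more.

Then comes the rest. The missing balance is 7.30% on Monday at 960 M·min but 4.40% on Tuesday at 864 M·min, so something also runs on plain hours. This flask stands longer than Tuesday's, so E should fall below 41.0%.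

The forecast gives Z 41.8%, E 39.2% and D 8.5%, and calls the gap “partly a first-order, time-driven loss”.

    G ⇌ E, rate k1*(cs1 - [E]) while solid is left; crystals form when [E] > cs1 (solubility = 0.0840 M, k = 0.350 /h)
    Z + X → E (k = 0.0280 /M/h)
    E ⇌ L (K = 1.70, k = 0.0220 /h)
    Z + E → J (k = 0.0120 /M/h)
    X + E → D (k = 0.0280 /M/h)

The flask holds Z 42.4% at charge-time 36.0 M·h, with E 39.2% and D 7.85%, and the forecast stands. With the conversion of E into L struck out, E reads 43.9%. Z moves by 5 points with X charged at 1.05 equiv or 1.37 equiv. A flask of 0.72 M Z at the same equivalents, read at 30 h, has charge-time 1296 M·min, as has Tuesday's reading at 12.0 h, 1300 M·min: Z 55.6% against 56.0%, but E 27.0% against 32.8%.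

The earlier runs and the new flask were generated by integration with constants of no real substance, noise included.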